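**Retrosynthetic overview**
1. Chain numbering: C1 = syringyl CH2, C2 (R), C3 (S), C4 = guaiacyl CH2. Target 13 comes from 12 by hydrogenolysis of two benzyl ethers. 12 comes from 11 by catalyst-controlled hydrogenation of a C1=C2 styrene bond, which sets C2.
2. Key disconnection C3–C4: 11 comes from the racemic secondary allylic chloride 6 and the benzylic zinc chloride 9 by a nickel/Pybox enantioconvergent Negishi coupling. This step joins the two halves, sets C3 and fixes the regiochemistry and alkene geometry.
3. Enabling feature: only C2 and C1 separate C3 from the syringyl ring. If C1 and C2 are carried as a C=C bond conjugated with that ring, C3 becomes the CH3-bearing end of a 1-aryl-allyl unit. Both enantiomers of the chloride, and its allylic isomer, then give one planar aryl-stabilised allyl radical, and the ring steers the new bond to C3.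
4. 6 comes from syringaldehyde 1 (O-benzylation, Wittig, MeMgBr, SOCl2). 9 comes from benzylic alcohol 7 (SOCl2, Zn/LiCl).
5. No ring is formed; both benzene rings are bought intact.

Key step: step 7

Assumption: for the new substrates of steps 7 and 8, and for the chiral borane of one fallback, the sense of induction is taken over from the parent reactions; if it proves opposite, the equally available antipode of the ligand or reagent is used and nothing else changes.

Step 1
Reactants: 1 syringaldehyde
Product: 2 4-(benzyloxy)-3,5-dimethoxybenzaldehyde
Conditions: BnBr, K2CO3, DMF, 60 °C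
Reagents that add atoms: benzyl bromide, BrCc1ccccc1
Why: Williamson ether synthesis on the acidic phenol; the benzyl ether should survive Grignard, organozinc, nickel and iridium chemistry and leaves only in the last step.

Step 2
Reactants: 2 4-(benzyloxy)-3,5-dimethoxybenzaldehyde; 3 2-(triphenyl-λ5-phosphanylidene)propanal
Product: 4 (E)-3-[4-(benzyloxy)-3,5-dimethoxyphenyl]-2-methylprop-2-enal
Conditions: toluene, 110 °C
Reagents that add atoms: none
Why: Wittig reaction of a stabilised α-methyl ylide with an aromatic aldehyde, which should give the (E)-enal (aryl trans to CHO) and installs C1, C2 and the C2 methyl group.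

Step 3
Reactants: 4 (E)-enal
Product: 5 racemic (E)-4-[4-(benzyloxy)-3,5-dimethoxyphenyl]-3-methylbut-3-en-2-ol
Conditions: MeMgBr, THF, −78 → 0 °C; then H2O
Reagents that add atoms: methylmagnesium bromide, C[Mg]Br
Why: 1,2-Grignard addition to an enal; the carbinol centre (future C3) is deliberately left racemic because step 7 erases and resets it.

Step 4
Reactants: 5 racemic allylic alcohol
Product: 6 racemic 2-(benzyloxy)-5-[(1E)-3-chloro-2-methylbut-1-en-1-yl]-1,3-dimethoxybenzene
Conditions: SOCl2, Et2O, −20 → 0 °C; volatiles removed cold, used crude
Reagents that add atoms: thionyl chloride, O=S(Cl)Cl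
Why: Chlorodehydroxylation of an activated secondary allylic alcohol through a chlorosulfite ion pair; the styrene-conjugated chloride is the thermodynamic isomer, and neither the racemic centre nor any allylic-transposed chloride matters because all of them converge in step 7.

Step 5
Reactants: 7 [4-(benzyloxy)-3-methoxyphenyl]methanol
Product: 8 1-(benzyloxy)-4-(chloromethyl)-2-methoxybenzene
Conditions: SOCl2, CH2Cl2, 0 °C
Reagents that add atoms: thionyl chloride, O=S(Cl)Cl
Why: Standard chlorodehydroxylation of an electron-rich primary benzylic alcohol, which creates no stereocentre.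

Step 6
Reactants: 8 benzylic chloride
Product: 9 [4-(benzyloxy)-3-methoxybenzyl]zinc chloride (LiCl-solubilised; decanted from excess zinc, titrated and kept as a THF stock solution)
Conditions: Zn dust, LiCl, THF, 25 °C
Reagents that add atoms: zinc, [Zn]
Why: LiCl-promoted direct insertion of zinc into a benzylic chloride, a mild method that tolerates aryl ethers and should keep Wurtz-type homocoupling low.

Step 7
Reactants: 6 racemic allylic chloride; 9 benzylic zinc chloride
Product: 11 2-(benzyloxy)-5-[(1E,3S)-4-[4-(benzyloxy)-3-methoxyphenyl]-2,3-dimethylbut-1-en-1-yl]-1,3-dimethoxybenzene, via planar allyl radical 10 (not isolated)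
Conditions: NiCl2·glyme (5 mol %), (R,R)-2,6-bis[4-(2-phenylethyl)-4,5-dihydrooxazol-2-yl]pyridine (5.5 mol %), NaCl (4 equiv), 9 (1.5 equiv, slow addition), DMA/DMF/THF, −10 °C
Reagents that add atoms: none
Why: Proposed new method: the closest known reaction type is the nickel/Pybox-catalysed enantioconvergent Negishi coupling of racemic secondary allylic chlorides with primary alkylzinc halides, and what is new here is the benzylic zinc partner and the 1-aryl-2-methyl-substituted allyl unit. A ligated Ni(I) species abstracts chlorine from either enantiomer of 6 (and from any allylic-transposed chloride), so that all isomers collapse to the one planar, syringyl-conjugated radical 10, which is captured by the chiral Ni(II)–benzyl complex formed from 9, and the resulting Ni(III) allyl/benzyl complex reductively eliminates to form C3–C4. The new stereocentre C3 (S) is controlled only by the C2-symmetric Pybox pocket during capture and reductive elimination, not by the substrate, so the whole racemate can be funnelled into one configuration instead of being limited to half as in a resolution. The step needs regioselectivity for the CH3-bearing allyl terminus, and the syringyl ring secures it because bond formation at C3 keeps the styrene conjugation and avoids the more hindered aryl-bearing carbon, while the (E)-alkene follows from the less strained allyl geometry in which the aryl group points away from C3. Homocoupling and an uncatalysed ionic background reaction are countered by slow addition of 9, low temperature and the strongly coordinating amide solvents, and the benzyl and methyl aryl ethers are inert. No ring is closed.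

Step 8
Reactants: 11 (1E,3S)-alkene
Product: 12 2-(benzyloxy)-5-[(2R,3S)-4-[4-(benzyloxy)-3-methoxyphenyl]-2,3-dimethylbutyl]-1,3-dimethoxybenzene
Conditions: [Ir(cod)(L*)]BArF (1–2 mol %, L* = ThrePHOX-type phosphinite–oxazoline), H2 (50 bar), CH2Cl2, 25 °C
Reagents that add atoms: none
Why: Iridium/N,P-ligand-catalysed asymmetric hydrogenation of an unfunctionalised (E)-trisubstituted 1-aryl-2-methylalkene, in which syn delivery of H2 to the face chosen by the ligand sets C2 as (R), the neighbouring C3 centre (H, CH3, CH2Ar) exerts only a weak bias, and the homogeneous catalyst leaves the benzyl ethers intact.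

Step 9
Reactants: 12 bis(benzyl ether)
Product: 13 4-[(2R,3S)-4-(4-hydroxy-3-methoxyphenyl)-2,3-dimethylbutyl]-2,6-dimethoxyphenol (target)
Conditions: H2 (1 atm), 10 % Pd/C, EtOAc/EtOH, 25 °C
Reagents that add atoms: none
Why: Heterogeneous palladium-catalysed hydrogenolysis of two aryl benzyl ethers; neither stereocentre is benzylic or acidic, so the configuration is untouched.

**Compound list**
1 | syringaldehyde (4-hydroxy-3,5-dimethoxybenzaldehyde) | COc1cc(C=O)cc(OC)c1O | starting material
2 | 4-(benzyloxy)-3,5-dimethoxybenzaldehyde | COc1cc(C=O)cc(OC)c1OCc1ccccc1 | intermediate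
3 | 2-(triphenyl-λ5-phosphanylidene)propanal | CC(C=O)=P(c1ccccc1)(c1ccccc1)c1ccccc1 | starting material
4 | (E)-3-[4-(benzyloxy)-3,5-dimethoxyphenyl]-2-methylprop-2-enal | O=C/C(C)=C/c1cc(OC)c(OCc2ccccc2)c(OC)c1 | intermediate
5 | racemic (E)-4-[4-(benzyloxy)-3,5-dimethoxyphenyl]-3-methylbut-3-en-2-ol | CC(O)/C(C)=C/c1cc(OC)c(OCc2ccccc2)c(OC)c1 | intermediate
6 | racemic 2-(benzyloxy)-5-[(1E)-3-chloro-2-methylbut-1-en-1-yl]-1,3-dimethoxybenzene | CC(Cl)/C(C)=C/c1cc(OC)c(OCc2ccccc2)c(OC)c1 | intermediate
7 | [4-(benzyloxy)-3-methoxyphenyl]methanol | COc1cc(CO)ccc1OCc1ccccc1 | starting material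
8 | 1-(benzyloxy)-4-(chloromethyl)-2-methoxybenzene | COc1cc(CCl)ccc1OCc1ccccc1 | intermediate
9 | [4-(benzyloxy)-3-methoxybenzyl]zinc chloride (THF solution, LiCl) | COc1cc(C[Zn]Cl)ccc1OCc1ccccc1 | intermediate
10 | (E)-4-[4-(benzyloxy)-3,5-dimethoxyphenyl]-3-methylbut-3-en-2-yl radical (delocalised allyl radical, one resonance form drawn) | C[CH]/C(C)=C/c1cc(OC)c(OCc2ccccc2)c(OC)c1 | intermediate
11 | 2-(benzyloxy)-5-[(1E,3S)-4-[4-(benzyloxy)-3-methoxyphenyl]-2,3-dimethylbut-1-en-1-yl]-1,3-dimethoxybenzene | COc1cc(C[C@H](C)/C(C)=C/c2cc(OC)c(OCc3ccccc3)c(OC)c2)ccc1OCc1ccccc1 | intermediate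
12 | 2-(benzyloxy)-5-[(2R,3S)-4-[4-(benzyloxy)-3-methoxyphenyl]-2,3-dimethylbutyl]-1,3-dimethoxybenzene | COc1cc(C[C@H](C)[C@H](C)Cc2cc(OC)c(OCc3ccccc3)c(OC)c2)ccc1OCc1ccccc1 | intermediate
13 | 4-[(2R,3S)-4-(4-hydroxy-3-methoxyphenyl)-2,3-dimethylbutyl]-2,6-dimethoxyphenol | COc1cc(C[C@H](C)[C@H](C)Cc2cc(OC)c(O)c(OC)c2)ccc1O | target

Total step count: 9. Longest linear sequence: 7 (steps 1–4 and 7–9).

**Steps most likely to fail**

Step 7. Possible failures are loss of enantiocontrol in the radical capture, bond formation at the aryl-bearing allyl terminus, an uncatalysed ionic background coupling, or homocoupling of the benzylic zinc reagent.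
- The fallback uses known chemistry and is stereospecific instead of stereoconvergent. It sets out from 5 and comes back at 11.
- Racemic 5 is resolved with immobilised Candida antarctica lipase B and vinyl acetate in MTBE. The enzyme should acylate the (R)-alcohol to the (R)-acetate F2 and leave the (S)-alcohol F1, which is separated by chromatography.
- Methyl chloroformate and pyridine convert F1 into the (S)-methyl carbonate F3.
- Palladium(0)-catalysed allylic coupling of F3 with 9 (Pd2(dba)3, PPh3, THF) proceeds by ionisation with inversion. With the hard organozinc nucleophile, transmetalation and reductive elimination then occur with retention.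
- The net inversion at the CH3-bearing terminus leads to 11 with the (S) configuration.

Step 8. Possible failures are poor facial selectivity through a mismatch with the C3 centre, or iridium-hydride-induced migration of the double bond towards C3 before reduction, which would erase the centre set in step 7.
- The fallback is a reagent-controlled hydroboration that sets out from 11 and comes back at 13.
- Monoisopinocampheylborane (the antipode derived from (−)-α-pinene is drawn) adds boron to the benzylic C1 and hydrogen to C2 in a syn fashion, giving the organoborane F4.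
- Oxidation in the same flask (NaBO3 or H2O2/NaOH), with retention, gives the (1S,2S,3S)-benzylic alcohol F5. Its C2 has the spatial arrangement of 13; the descriptor changes only because of the hydroxyl group at C1.
- Hydrogenolysis over Pd(OH)2/C under H2 in EtOH with a little acetic acid removes the benzylic hydroxyl group and both benzyl ethers, giving 13 directly.

Step 4. The likely failure is ionisation of the chloride during concentration, followed by hydrolysis or loss of HCl.
- The fallback sets out from 4 and comes back at 6.
- Wittig methylenation of 4 (methyltriphenylphosphonium bromide, KOtBu, THF) gives the (E)-aryl diene F6.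
- One equivalent of anhydrous HCl in Et2O/CH2Cl2 at low temperature protonates the terminal CH2 to give the same aryl-stabilised allyl cation, and chloride collapses at the CH3-bearing terminus.
- Neither water nor SO2 is formed, so the solution of 6 can be carried into step 7 after a solvent switch without isolation.

**Further compounds**
F1 | step 7 | (2S,3E)-4-[4-(benzyloxy)-3,5-dimethoxyphenyl]-3-methylbut-3-en-2-ol | C[C@H](O)/C(C)=C/c1cc(OC)c(OCc2ccccc2)c(OC)c1
F2 | step 7 | (2R,3E)-4-[4-(benzyloxy)-3,5-dimethoxyphenyl]-3-methylbut-3-en-2-yl acetate | C[C@@H](OC(C)=O)/C(C)=C/c1cc(OC)c(OCc2ccccc2)c(OC)c1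
F3 | step 7 | (2S,3E)-4-[4-(benzyloxy)-3,5-dimethoxyphenyl]-3-methylbut-3-en-2-yl methyl carbonate | C[C@H](OC(=O)OC)/C(C)=C/c1cc(OC)c(OCc2ccccc2)c(OC)c1
F4 | step 8 | (isopinocampheyl)[1-[4-(benzyloxy)-3,5-dimethoxyphenyl]-4-[4-(benzyloxy)-3-methoxyphenyl]-2,3-dimethylbutyl]borane, configured as F5 | COc1cc(C[C@H](C)[C@H](C)[C@H](B[C@H]4C[C@H]5C[C@@H]([C@@H]4C)C5(C)C)c2cc(OC)c(OCc3ccccc3)c(OC)c2)ccc1OCc1ccccc1
F5 | step 8 | (1S,2S,3S)-1-[4-(benzyloxy)-3,5-dimethoxyphenyl]-4-[4-(benzyloxy)-3-methoxyphenyl]-2,3-dimethylbutan-1-ol | COc1cc(C[C@H](C)[C@H](C)[C@H](O)c2cc(OC)c(OCc3ccccc3)c(OC)c2)ccc1OCc1ccccc1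
F6 | step 4 | 2-(benzyloxy)-1,3-dimethoxy-5-[(1E)-2-methylbuta-1,3-dien-1-yl]benzene | C=C/C(C)=C/c1cc(OC)c(OCc2ccccc2)c(OC)c1
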